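**Plan**

- Retrosynthesis: the C8–prenyl bond is cut first, then the C5–C6 bond of benzene ring A. Ring A (C4a, C5, C6, C7, C8, C8a of the 2H-chromene) has oxygen on C5, C7 and C8a and a benzoyl group on C6, the pattern of a folded triketide. It therefore unfolds into a 4-alkoxy-2-pyranone in which C5 is the lactone carbonyl, C7 the carbon on the ring oxygen, C8a the alkoxy carbon, and C6 the CH2 of a phenacyl arm.
- Earlier cuts: the CH2–C(=O)Ph bond of that arm, then C4–C4a and O1–C2 of the dimethylpyran ring.
- Forward: hydroxypyranone 1 and enal 2 give, through oxatriene 3, pyranopyranone 4 (dimethylpyran ring first); acylation of its methyl group with methyl benzoate 5 gives phenacyl pyranone 6.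
- Mg(OMe)2 then converts 6, through ring-opened ester 7, into chromene 8 (benzene ring A second), and prenyl bromide 9 places the side chain on C8 to give target 10.
- Stereochemistry: the target has no stereocentre; C3=C4 is cis by ring constraint and the prenyl alkene carries two identical methyl groups, so nothing has to be controlled.

Key step: step 3

Assumption: metal enolates, phenoxides and chelates that are only protonated on work-up, and keto–enol tautomers, are treated as forms of the numbered compound they derive from; chromene numbering (O1, C2, C3, C4, C4a, C5 to C8, C8a) is used for 8 and 10.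

**Step 1**
Reactants: 1 4-hydroxy-6-methyl-2H-pyran-2-one; 2 3-methylbut-2-enal
Product: 4 2,2,7-trimethyl-2H,5H-pyrano[4,3-b]pyran-5-one, via alkylidene pyrandione 3 (not isolated)
Conditions: ethylenediammonium diacetate (10 mol%), CH2Cl2, 40 °C
Reagents that add atoms: 3-methylbut-2-enal (2), CC(C)=CC=O
Why: Amine-catalysed Knoevenagel condensation at C3 of the hydroxypyranone should give 1-oxatriene 3, whose oxa-6π electrocyclisation through the C4 oxygen closes the 2,2-dimethyl-2H-pyran ring (formal [3+3] annulation), a standard reaction of cyclic 1,3-dicarbonyl compounds with β,β-disubstituted enals.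

**Step 2**
Reactants: 4 2,2,7-trimethyl-2H,5H-pyrano[4,3-b]pyran-5-one; 5 methyl benzoate
Product: 6 2,2-dimethyl-7-(2-oxo-2-phenylethyl)-2H,5H-pyrano[4,3-b]pyran-5-one
Conditions: LiN(i-Pr)2 (2.2 equiv, commercial solution), THF, −78 °C; then PhCO2Me, −78 → 0 °C; then 1 M HCl to pH 4, 0 °C
Reagents that add atoms: methyl benzoate (5), COC(=O)c1ccccc1
Why: The 7-methyl group is the doubly vinylogous α-position of the lactone (CH3–C7=C8–C8a=C4a–C5=O) and the only acidic C–H because C4a is substituted, so the extended lithium enolate should undergo Claisen-type acylation with the non-enolisable ester, the second equivalent of base holding the more acidic β-keto product as its enolate and so blocking a second addition.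

**Step 3**
Reactants: 6 2,2-dimethyl-7-(2-oxo-2-phenylethyl)-2H,5H-pyrano[4,3-b]pyran-5-one
Product: 8 (5,7-dihydroxy-2,2-dimethyl-2H-chromen-6-yl)(phenyl)methanone, via ring-opened methyl ester 7 (not isolated)
Conditions: Mg(OMe)2 (4 equiv, commercial solution), MeOH, 65 °C; then 1 M HCl, 0 °C
Reagents that add atoms: none
Why: Methoxide adds to the lactone carbonyl (future C5) and cleaves the acyl–oxygen bond, giving methyl ester 7 on the enol-ether carbon C4a together with a magnesium-chelated β-diketone enolate; the central diketone carbon (the former phenacyl CH2, future C6) then attacks the ester carbonyl, methoxide is expelled and the cyclic triketone enolises to the benzene ring. The closest known reaction is the Mg(OMe)2-induced Claisen recyclisation of 4-oxygenated 6-(2-oxoalkyl)-2-pyranones to acylphloroglucinols. Benzene ring A closes in a 6-exo-trig Claisen (Dieckmann-type) mode, forming the C5–C6 bond next to the dimethylpyran ring already present. No stereocentre is formed. The step needs C-acylation to prevail over return to the lactone, over an aldol-type closure and over retro-Claisen loss of the benzoyl group. The substrate provides for this: the cis C4a=C8a double bond locked in the pyran ring keeps ester and diketone chain within bonding distance, C4a carries no hydrogen so no ester-side carbanion can start an aldol closure, the magnesium chelate keeps the diketone as a C-nucleophilic enolate, and aromatisation makes the closure irreversible.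

**Step 4**
Reactants: 8 (5,7-dihydroxy-2,2-dimethyl-2H-chromen-6-yl)(phenyl)methanone; 9 1-bromo-3-methylbut-2-ene
Product: 10 [5,7-dihydroxy-2,2-dimethyl-8-(3-methylbut-2-en-1-yl)-2H-chromen-6-yl](phenyl)methanone
Conditions: 10% aq. KOH (2.5 equiv), 0 °C; then 9 (1.1 equiv), 0 °C → rt; then 1 M HCl
Reagents that add atoms: 1-bromo-3-methylbut-2-ene (9), CC(C)=CCBr
Why: C-alkylation of an ambident phenoxide (the usual C-prenylation of acylphloroglucinols): in water the phenoxide oxygens are hydrogen-bonded, so the allylic bromide should be attacked by C8, the only unsubstituted ring carbon, ortho to O7 and para to O5, and the near-stoichiometric amount of bromide at low temperature limits O-alkylation and a second, dearomatising alkylation.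

**Compound list**

1 | 4-hydroxy-6-methyl-2H-pyran-2-one | CC1=CC(O)=CC(=O)O1 | starting material
2 | 3-methylbut-2-enal | CC(C)=CC=O | starting material
3 | 6-methyl-3-(3-methylbut-2-en-1-ylidene)-2H-pyran-2,4(3H)-dione | CC1=CC(=O)C(=CC=C(C)C)C(=O)O1 | intermediate (not isolated)
4 | 2,2,7-trimethyl-2H,5H-pyrano[4,3-b]pyran-5-one | CC1=CC2=C(C=CC(C)(C)O2)C(=O)O1 | intermediate
5 | methyl benzoate | COC(=O)c1ccccc1 | starting material
6 | 2,2-dimethyl-7-(2-oxo-2-phenylethyl)-2H,5H-pyrano[4,3-b]pyran-5-one | O=C1OC(CC(=O)c2ccccc2)=CC3=C1C=CC(C)(C)O3 | intermediate
7 | methyl 6-(2,4-dioxo-4-phenylbutyl)-2,2-dimethyl-2H-pyran-5-carboxylate | COC(=O)C1=C(CC(=O)CC(=O)c2ccccc2)OC(C)(C)C=C1 | intermediate (not isolated)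
8 | (5,7-dihydroxy-2,2-dimethyl-2H-chromen-6-yl)(phenyl)methanone (6-benzoyl-5,7-dihydroxy-2,2-dimethyl-2H-chromene) | CC1(C)C=Cc2c(O)c(C(=O)c3ccccc3)c(O)cc2O1 | intermediate
9 | 1-bromo-3-methylbut-2-ene | CC(C)=CCBr | starting material
10 | [5,7-dihydroxy-2,2-dimethyl-8-(3-methylbut-2-en-1-yl)-2H-chromen-6-yl](phenyl)methanone | CC(C)=CCc1c(O)c(C(=O)c2ccccc2)c(O)c2c1OC(C)(C)C=C2 | target

**Step count**

Total steps: 4. Longest linear sequence: 4 steps (1 → 4 → 6 → 8 → 10).

**Steps most likely to fail**

1. Step 3. After methoxide opens the lactone, the chain may simply close back to the pyranone, or methoxide may cleave the β-diketone (retro-Claisen loss of the benzoyl group) faster than the deactivated, enol-ether-conjugated ester is attacked. Fallback: benzene ring A would be taken ready-made and the dimethylpyran ring annulated onto it. Setting out from 3-methylbut-2-enal 2, condensation with purchased 2,4,6-trihydroxybenzophenone F1 under ethylenediammonium diacetate catalysis (or in pyridine at 110 °C) should proceed by Knoevenagel condensation at a free ring carbon and oxa-6π electrocyclisation of the resulting ortho-quinone methide. This comes back to the route at chromene 8. Ring closure through a hydroxyl ortho to the benzoyl group competes with closure through the para hydroxyl, so the regioisomeric chromenes would have to be separated by chromatography.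

2. Step 4. O-alkylation of the phenoxide, a second dearomatising alkylation at C8, or hydrolysis of the allylic bromide in the aqueous base may outrun mono-C-alkylation. Fallback: the prenyl group would be delivered intramolecularly. Setting out from chromene 8, decarboxylative O-allylation of the less hindered 7-hydroxyl with tert-butyl 2-methylbut-3-en-2-yl carbonate and Pd(PPh3)4 (zerovalent palladium, catalytic) in THF at 0 °C should give (5-hydroxy-2,2-dimethyl-7-[(2-methylbut-3-en-2-yl)oxy]-2H-chromen-6-yl)(phenyl)methanone F2. Heating F2 in toluene at 110 °C should trigger an aromatic Claisen rearrangement to C8, the only free ortho position, which turns the 1,1-dimethylallyl ether into the C-prenyl group and comes back to the route at target 10.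

3. Step 2. Proton transfer from the acylated product to the lithiated pyranone may stop the acylation halfway, or the carbanion may add twice to the ester. Fallback: the oxidation level would be changed. Setting out from pyranopyranone 4, deprotonation with LiN(i-Pr)2 (1.1 equiv, THF, −78 °C) and aldol addition to benzaldehyde should give racemic 7-(2-hydroxy-2-phenylethyl)-2,2-dimethyl-2H,5H-pyrano[4,3-b]pyran-5-one F3. Oxidation of F3 with Dess–Martin periodinane in CH2Cl2 comes back to the route at phenacyl pyranone 6.

**Further compounds**

F1 | step 3 | 2,4,6-trihydroxybenzophenone | O=C(c1ccccc1)c1c(O)cc(O)cc1O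
F2 | step 4 | (5-hydroxy-2,2-dimethyl-7-[(2-methylbut-3-en-2-yl)oxy]-2H-chromen-6-yl)(phenyl)methanone | C=CC(C)(C)Oc1cc2OC(C)(C)C=Cc2c(O)c1C(=O)c1ccccc1
F3 | step 2 | 7-(2-hydroxy-2-phenylethyl)-2,2-dimethyl-2H,5H-pyrano[4,3-b]pyran-5-one (racemic) | O=C1OC(CC(O)c2ccccc2)=CC3=C1C=CC(C)(C)O3
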